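**Retrosynthetic overview**

- Feature (isoflavone numbering): ring C (O1–C2–C3–C4–C4a–C8a) together with the oxygen-bearing carbon C8 on C8a is the full skeleton of kojic acid. Only C5, C6 and C7 of ring A are missing.
- Last disconnection: the two methoxymethyl (MOM) ethers on O8 and O3'.
- Key disconnection: C4a–C5 of ring A, by 6π closure of a 1-aminohexatrienol (C5=C6, C7=C8, C8a=C4a) with loss of Me2NH. The trienol is the enol of an enaminone in which C5 comes from Bredereck's reagent and the C6–C7 unit (MeOCH2–C=O) is attached to C8 by vinylogous acylation.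
- Ring B is joined at C3 by Suzuki coupling of kojic acid 5-triflate with the boronate from meta-selective C–H borylation of MOM-protected 2,3-dimethoxyphenol.
- Ring order: rings C and B are bought; ring A is the only ring formed and is formed last.

Key step: step 8

Remark (assumption): the target is achiral. C8 is a racemic, enolisable centre in 11 and 13 and becomes an aromatic carbon in step 8, so no stereocontrol is needed. Isoflavone numbering is used for all intermediates.

**Route**

Step 1
Reactants: 1 kojic acid (5-hydroxy-2-(hydroxymethyl)-4H-pyran-4-one)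
Product: 2 6-(hydroxymethyl)-4-oxo-4H-pyran-3-yl trifluoromethanesulfonate
Conditions: PhNTf2 (1.05 equiv), Et3N (1.2 equiv), DMF, 0 °C to rt
Reagents that add atoms: N-phenylbis(trifluoromethanesulfonimide), O=S(=O)(N(c1ccccc1)S(=O)(=O)C(F)(F)F)C(F)(F)F
Why: The enolic 5-OH (pKa about 8) is deprotonated by Et3N and sulfonylated by the mild triflyl donor PhNTf2, whereas the neutral primary alcohol should not react (chemoselective O-triflation of an acidic enol).

Step 2
Reactants: 2 6-(hydroxymethyl)-4-oxo-4H-pyran-3-yl trifluoromethanesulfonate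
Product: 3 6-[(methoxymethoxy)methyl]-4-oxo-4H-pyran-3-yl trifluoromethanesulfonate
Conditions: MOMCl (1.5 equiv), i-Pr2NEt (2 equiv), CH2Cl2, 0 °C to rt
Reagents that add atoms: chloromethyl methyl ether, COCCl
Why: Standard alkylation of a primary alcohol to its MOM acetal with a hindered amine base; the pyranone triflate is inert to these conditions.

Step 3
Reactants: 4 2,3-dimethoxyphenol
Product: 5 1,2-dimethoxy-3-(methoxymethoxy)benzene
Conditions: MOMCl (1.3 equiv), i-Pr2NEt (2 equiv), CH2Cl2, 0 °C to rt
Reagents that add atoms: chloromethyl methyl ether, COCCl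
Why: Standard MOM protection of a phenol; the acetal masks the acidic OH for the borylation and tolerates every basic step up to step 9.

Step 4
Reactants: 5 1,2-dimethoxy-3-(methoxymethoxy)benzene
Product: 6 2-[3,4-dimethoxy-5-(methoxymethoxy)phenyl]-4,4,5,5-tetramethyl-1,3,2-dioxaborolane
Conditions: [Ir(OMe)(cod)]2 (1.5 mol%), 4,4'-di-tert-butyl-2,2'-bipyridine (3 mol%), B2pin2 (1.0 equiv), THF, 80 °C
Reagents that add atoms: bis(pinacolato)diboron, CC1(C)OB(OC1(C)C)B1OC(C)(C)C(C)(C)O1
Why: Iridium-catalysed aromatic C–H borylation is sterically controlled and avoids positions ortho to substituents, so in this 1,2,3-trisubstituted arene only C5 (meta to OMOM and to the outer OMe) should be borylated.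

Step 5
Reactants: 3 6-[(methoxymethoxy)methyl]-4-oxo-4H-pyran-3-yl trifluoromethanesulfonate; 6 2-[3,4-dimethoxy-5-(methoxymethoxy)phenyl]-4,4,5,5-tetramethyl-1,3,2-dioxaborolane
Product: 7 5-[3,4-dimethoxy-5-(methoxymethoxy)phenyl]-2-[(methoxymethoxy)methyl]-4H-pyran-4-one
Conditions: Pd(PPh3)4 (5 mol%), K3PO4 (2.5 equiv), 1,4-dioxane/H2O (10:1), 80 °C
Reagents that add atoms: none
Why: Suzuki–Miyaura coupling; the electron-poor pyranone triflate should add readily to zerovalent palladium, and the acetals and the pyranone tolerate K3PO4 with little water.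

Step 6
Reactants: 7 5-[3,4-dimethoxy-5-(methoxymethoxy)phenyl]-2-[(methoxymethoxy)methyl]-4H-pyran-4-one; 8 N,2-dimethoxy-N-methylacetamide
Product: 11 5-[3,4-dimethoxy-5-(methoxymethoxy)phenyl]-2-[3-methoxy-1-(methoxymethoxy)-2-oxopropyl]-4H-pyran-4-one (racemic), via lithium dienolate 9 (not isolated), via lithium hemiaminal alkoxide 10 (not isolated)
Conditions: LiN(SiMe3)2 (1.1 equiv), THF, −78 °C; then 8 (1.3 equiv), −78 to −30 °C; aq. NH4Cl
Reagents that add atoms: none
Why: The 2-CH2 group of a 4-pyranone is vinylogously α to the C4 carbonyl, so the amide base should give dienolate 9, which is acylated at the exocyclic carbon by the N-methoxy-N-methylamide through the chelated adduct 10 that collapses only on quench (vinylogous Claisen-type acylation, Weinreb ketone synthesis), so the more acidic product cannot quench 9; the new C8 centre is racemic and is erased in step 8.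

Step 7
Reactants: 11 5-[3,4-dimethoxy-5-(methoxymethoxy)phenyl]-2-[3-methoxy-1-(methoxymethoxy)-2-oxopropyl]-4H-pyran-4-one; 12 tert-butoxybis(dimethylamino)methane (Bredereck's reagent)
Product: 13 5-[3,4-dimethoxy-5-(methoxymethoxy)phenyl]-2-[(3Z)-4-(dimethylamino)-3-methoxy-1-(methoxymethoxy)-2-oxobut-3-en-1-yl]-4H-pyran-4-one (racemic)
Conditions: 12 (1.5 equiv), toluene, 50 °C, N2 stream
Reagents that add atoms: none
Why: Aminomethylenation of an activated methylene: C8 has one hydrogen and can only add the reagent reversibly, so the enaminone can form only at the CH2OMe carbon C6, and unlike a formamide dimethyl acetal this reagent cannot O-methylate the acidic C7/C8 enol; the amino group should end up trans to the ketone (Z by priority).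

Step 8
Reactants: 13 5-[3,4-dimethoxy-5-(methoxymethoxy)phenyl]-2-[(3Z)-4-(dimethylamino)-3-methoxy-1-(methoxymethoxy)-2-oxobut-3-en-1-yl]-4H-pyran-4-one
Product: 16 7-hydroxy-3-[3,4-dimethoxy-5-(methoxymethoxy)phenyl]-6-methoxy-8-(methoxymethoxy)-4H-chromen-4-one, via trienol 14 (not isolated), via amino-dihydrochromenone 15 (not isolated)
Conditions: PivOH (0.2 equiv), 1,2-dichlorobenzene (0.02 M), 150 °C, argon stream
Reagents that add atoms: none
Why: Proposed new method: tautomerisation of the C7 ketone of 13 toward C8 (its only α-hydrogen; the enol is conjugated with ring C) gives the 1-aminohexatrienol 14 (C5=C6, C7=C8, C8a=C4a), a push–pull triene with the amine on C5 and the C4 carbonyl on C4a, which should close ring A thermally by a disrotatory 6π electrocyclisation that forms the C4a–C5 bond (six-membered carbocycle, 15). In 15 the amine is β to the C4 ketone and, after disrotation of the H-inside/NMe2-outside triene, trans to the acidic C4a–H, so β-elimination of dimethylamine should aromatise ring A irreversibly to the 7-hydroxychromone 16. The closest known reaction type is the thermal benzannulation of 1-dialkylaminohexa-1,3,5-trienes by 6π closure with amine loss, which has not been shown with the C2=C3 bond of a 4-pyranone and an enol formed in the flask as two of the three double bonds. A polar reading gives the same bond: C4a is the terminus of the dienol O7–C7=C8–C8a=C4a and the α-carbon of the vinylogous ester, and C5 is iminium-like once the enaminone is protonated, which is why a weak acid is added. The step leaves no stereocentre, since the C8 centre of 13 and the two sp3 centres of 15 all become aromatic carbons. The selectivity needed is C–C closure at C4a, secured because C4a is the only carbon that closes a six-membered ring onto C5 and because C6 has no hydrogen, so the ketone can enolise only toward C8; sweeping out Me2NH protects C2 of ring C from amine addition.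

Step 9
Reactants: 16 7-hydroxy-3-[3,4-dimethoxy-5-(methoxymethoxy)phenyl]-6-methoxy-8-(methoxymethoxy)-4H-chromen-4-one
Product: 17 7,8-dihydroxy-3-(3-hydroxy-4,5-dimethoxyphenyl)-6-methoxy-4H-chromen-4-one (target)
Conditions: HCl (1.25 M in MeOH), 40 °C, argon
Reagents that add atoms: none
Why: Acid-catalysed transacetalisation to methanol should cleave both aryl MOM ethers, while the three aryl methyl ethers and the chromone are stable to dilute HCl; argon protects the electron-rich catechol.

**Compound list**

1 | kojic acid, 5-hydroxy-2-(hydroxymethyl)-4H-pyran-4-one | OCc1cc(=O)c(O)co1 | starting material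
2 | 6-(hydroxymethyl)-4-oxo-4H-pyran-3-yl trifluoromethanesulfonate | OCc1cc(=O)c(OS(=O)(=O)C(F)(F)F)co1 | intermediate
3 | 6-[(methoxymethoxy)methyl]-4-oxo-4H-pyran-3-yl trifluoromethanesulfonate | COCOCc1cc(=O)c(OS(=O)(=O)C(F)(F)F)co1 | intermediate
4 | 2,3-dimethoxyphenol | COc1cccc(O)c1OC | starting material
5 | 1,2-dimethoxy-3-(methoxymethoxy)benzene | COCOc1cccc(OC)c1OC | intermediate
6 | 2-[3,4-dimethoxy-5-(methoxymethoxy)phenyl]-4,4,5,5-tetramethyl-1,3,2-dioxaborolane | COCOc1cc(B2OC(C)(C)C(C)(C)O2)cc(OC)c1OC | intermediate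
7 | 5-[3,4-dimethoxy-5-(methoxymethoxy)phenyl]-2-[(methoxymethoxy)methyl]-4H-pyran-4-one | COCOCc1cc(=O)c(-c2cc(OCOC)c(OC)c(OC)c2)co1 | intermediate
8 | N,2-dimethoxy-N-methylacetamide | COCC(=O)N(C)OC | starting material
9 | lithium dienolate of 7, lithium 3-aryl-6-[(methoxymethoxy)methylidene]-6H-pyran-4-olate (exocyclic geometry not defined; not isolated) | COCOC=C1C=C(O[Li])C(-c2cc(OCOC)c(OC)c(OC)c2)=CO1 | intermediate
10 | lithium alkoxide of the N-methoxy-N-methyl hemiaminal from 9 and 8 (not isolated) | COCC(O[Li])(N(C)OC)C(OCOC)c1cc(=O)c(-c2cc(OCOC)c(OC)c(OC)c2)co1 | intermediate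
11 | 5-[3,4-dimethoxy-5-(methoxymethoxy)phenyl]-2-[3-methoxy-1-(methoxymethoxy)-2-oxopropyl]-4H-pyran-4-one (racemic) | COCC(=O)C(OCOC)c1cc(=O)c(-c2cc(OCOC)c(OC)c(OC)c2)co1 | intermediate
12 | tert-butoxybis(dimethylamino)methane | CN(C)C(OC(C)(C)C)N(C)C | starting material
13 | 5-[3,4-dimethoxy-5-(methoxymethoxy)phenyl]-2-[(3Z)-4-(dimethylamino)-3-methoxy-1-(methoxymethoxy)-2-oxobut-3-en-1-yl]-4H-pyran-4-one (racemic; key-step precursor) | CN(C)/C=C(\OC)C(=O)C(OCOC)c1cc(=O)c(-c2cc(OCOC)c(OC)c(OC)c2)co1 | intermediate
14 | trienol of 13, 2-[4-(dimethylamino)-2-hydroxy-3-methoxy-1-(methoxymethoxy)buta-1,3-dien-1-yl]-5-aryl-4H-pyran-4-one, with C6 and C8a cis across C7=C8 (not isolated) | CN(C)/C=C(\OC)/C(O)=C(/OCOC)c1cc(=O)c(-c2cc(OCOC)c(OC)c(OC)c2)co1 | intermediate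
15 | 5-(dimethylamino)-7-hydroxy-6-methoxy-8-(methoxymethoxy)-3-aryl-4a,5-dihydro-4H-chromen-4-one, racemic, 4a-H and 5-H cis (not isolated) | CN(C)[C@H]1C(OC)=C(O)C(OCOC)=C2OC=C(-c3cc(OCOC)c(OC)c(OC)c3)C(=O)[C@@H]12 | intermediate
16 | 7-hydroxy-3-[3,4-dimethoxy-5-(methoxymethoxy)phenyl]-6-methoxy-8-(methoxymethoxy)-4H-chromen-4-one (key-step product) | COc1cc2c(=O)c(-c3cc(OCOC)c(OC)c(OC)c3)coc2c(OCOC)c1O | intermediate
17 | 7,8-dihydroxy-3-(3-hydroxy-4,5-dimethoxyphenyl)-6-methoxy-4H-chromen-4-one | COc1cc2c(=O)c(-c3cc(O)c(OC)c(OC)c3)coc2c(O)c1O | target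

**Step count**

Total: 9 steps. Longest linear sequence: 7 steps (1, 2, 5, 6, 7, 8, 9 from kojic acid; equally 3, 4, 5, 6, 7, 8, 9 from 2,3-dimethoxyphenol).

**Steps most likely to fail, with fallbacks**

1. Step 8 (proposed new method). The triene may not close because the C2=C3 bond of ring C is reluctant to give up its conjugation, and meanwhile the enaminone may be consumed by hydrolysis or by amine addition at C2 with ring opening.
Fallback (known chemistry; sets out from 6 and comes back at 17): ring A is taken from an acetophenone and ring C is built on it, so that 6 is coupled to a 3-iodochromone.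
   - Purchased 2',3',4'-trihydroxyacetophenone (CC(=O)c1ccc(O)c(O)c1O) would be protected at its two non-chelated hydroxyls with MOMCl/i-Pr2NEt to give 1-[2-hydroxy-3,4-bis(methoxymethoxy)phenyl]ethanone F1.
   - N-Bromosuccinimide in MeCN would brominate para to the free phenol to give 1-[5-bromo-2-hydroxy-3,4-bis(methoxymethoxy)phenyl]ethanone F2.
   - Copper-catalysed methoxylation (NaOMe, CuBr, DMF/MeOH, 110 °C) would give 1-[2-hydroxy-5-methoxy-3,4-bis(methoxymethoxy)phenyl]ethanone F3.
   - Condensation with N,N-dimethylformamide dimethyl acetal would give the enaminone (E)-3-(dimethylamino)-1-[2-hydroxy-5-methoxy-3,4-bis(methoxymethoxy)phenyl]prop-2-en-1-one F4.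
   - Iodine in CHCl3 at rt would cyclise and iodinate it to 3-iodo-6-methoxy-7,8-bis(methoxymethoxy)-4H-chromen-4-one F5.
   - Suzuki–Miyaura coupling of F5 with 6 under the conditions of step 5 would give 3-[3,4-dimethoxy-5-(methoxymethoxy)phenyl]-6-methoxy-7,8-bis(methoxymethoxy)-4H-chromen-4-one F6.
   - The acid conditions of step 9 would then release 17.

2. Step 7. The aminomethylenation may stall because the alkoxide set free removes the more acidic C8–H first and the reagent then adds only reversibly at C8, or the product may cyclise and decompose uncontrolled at the temperature needed.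
Fallback (sets out from 11 and comes back at 13): 11 would be deprotonated twice with LiN(i-Pr)2 (2.2 equiv, THF, −78 °C), first at C8 and then at C6. The more reactive C6 terminus of the dianion would be formylated with ethyl formate to give the hydroxymethylene ketone 5-[3,4-dimethoxy-5-(methoxymethoxy)phenyl]-2-[4-hydroxy-3-methoxy-1-(methoxymethoxy)-2-oxobut-3-en-1-yl]-4H-pyran-4-one F7. Condensation of F7 with dimethylamine (THF, rt) would give 13.

3. Step 6. Deprotonation may compete at ring C–H positions, or the α-alkoxy carbanion may be too short-lived or too hindered to be acylated cleanly.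
Fallback (sets out from 7 and comes back at 11): soft enolisation with TBSOTf/2,6-lutidine (CH2Cl2, 0 °C) would give the neutral silyl dienol ether 4-(tert-butyldimethylsilyloxy)-5-[3,4-dimethoxy-5-(methoxymethoxy)phenyl]-2-[(methoxymethoxy)methylidene]-2H-pyran F8. A vinylogous Mukaiyama aldol addition to methoxyacetaldehyde (BF3·OEt2, CH2Cl2, −78 °C) would give the alcohol 5-[3,4-dimethoxy-5-(methoxymethoxy)phenyl]-2-[2-hydroxy-3-methoxy-1-(methoxymethoxy)propyl]-4H-pyran-4-one F9 as a diastereomer mixture. Oxidation with Dess–Martin periodinane would give 11.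

Further compounds
F1 | step 8 | 1-[2-hydroxy-3,4-bis(methoxymethoxy)phenyl]ethanone | CC(=O)c1ccc(OCOC)c(OCOC)c1O
F2 | step 8 | 1-[5-bromo-2-hydroxy-3,4-bis(methoxymethoxy)phenyl]ethanone | CC(=O)c1cc(Br)c(OCOC)c(OCOC)c1O
F3 | step 8 | 1-[2-hydroxy-5-methoxy-3,4-bis(methoxymethoxy)phenyl]ethanone | CC(=O)c1cc(OC)c(OCOC)c(OCOC)c1O
F4 | step 8 | (E)-3-(dimethylamino)-1-[2-hydroxy-5-methoxy-3,4-bis(methoxymethoxy)phenyl]prop-2-en-1-one | CN(C)/C=C/C(=O)c1cc(OC)c(OCOC)c(OCOC)c1O
F5 | step 8 | 3-iodo-6-methoxy-7,8-bis(methoxymethoxy)-4H-chromen-4-one | COc1cc2c(=O)c(I)coc2c(OCOC)c1OCOC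
F6 | step 8 | 3-[3,4-dimethoxy-5-(methoxymethoxy)phenyl]-6-methoxy-7,8-bis(methoxymethoxy)-4H-chromen-4-one | COc1cc2c(=O)c(-c3cc(OCOC)c(OC)c(OC)c3)coc2c(OCOC)c1OCOC
F7 | step 7 | 5-[3,4-dimethoxy-5-(methoxymethoxy)phenyl]-2-[4-hydroxy-3-methoxy-1-(methoxymethoxy)-2-oxobut-3-en-1-yl]-4H-pyran-4-one (chelated hydroxymethylene tautomer, racemic) | O/C=C(/OC)C(=O)C(OCOC)c1cc(=O)c(-c2cc(OCOC)c(OC)c(OC)c2)co1
F8 | step 6 | 4-(tert-butyldimethylsilyloxy)-5-[3,4-dimethoxy-5-(methoxymethoxy)phenyl]-2-[(methoxymethoxy)methylidene]-2H-pyran (exocyclic geometry not defined) | COCOC=C1C=C(O[Si](C)(C)C(C)(C)C)C(-c2cc(OCOC)c(OC)c(OC)c2)=CO1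
F9 | step 6 | 5-[3,4-dimethoxy-5-(methoxymethoxy)phenyl]-2-[2-hydroxy-3-methoxy-1-(methoxymethoxy)propyl]-4H-pyran-4-one (diastereomer mixture) | COCC(O)C(OCOC)c1cc(=O)c(-c2cc(OCOC)c(OC)c(OC)c2)co1
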